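**Plan**

1. Retrosynthesis: the spiro-epoxide goes back to an exocyclic methylene (hydroxyl-directed epoxidation). The methylene and the tertiary alcohol go back to one oxygen bridging ring D (eliminative ether opening).
2. Strategic cut: the bond from the ester-bearing quaternary carbon to the spiro carbon and the bond from its CH2 neighbour to the carbinol carbon are broken together as a retro-[3+2]. This works because the carbinol carbon and the spiro carbon are 1,4-related in ring D and carry their oxygens on the same face, so a single oxygen can join them as a five-membered carbonyl ylide (O–C(Me)–C(=O)–C(Me)–C(Me)=), with CH2=C(CO2Me) as the two-carbon partner. Rings C and D (the whole bicyclo[3.3.1]nonane) thereby fall back to a ring-A/B lactone-diene carrying an acrylate and a diazo-diketone arm.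
3. Forward order: ring B first (one-carbon ring expansion of (+)-dihydrocarvone; its hydroxy-isopropyl group becomes the lactone CMe2–O), then the two arms, then the diene and ring A, then rings C and D in one step, then the epoxide.
4. Stereochemistry: the ring-B quaternary carbon comes from ligand-controlled copper conjugate addition; the adjacent CH from equilibration trans to it; the acyclic quaternary carbon from Fráter–Seebach chelate control starting from (R)-3-hydroxybutanoate (its carbinol is later oxidised to the acetyl group); the three remaining carbon centres from the tether-controlled cycloaddition; the epoxide from delivery by the tertiary OH.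

Key step: step 20

Assumption: commercial (+)-dihydrocarvone is taken as the 5R compound (mixture of C2 epimers); C2 is erased in step 4 and the 5R carbon becomes sp2 in step 13.

**Route**

Step 1
Reactants: 1 methyl (R)-3-hydroxybutanoate
Product: 2 2-(trimethylsilyl)ethyl (R)-3-hydroxybutanoate
Conditions: Me3SiCH2CH2OH (3 equiv), Ti(OiPr)4 (10 mol %), toluene, 100 °C, MeOH distilled off
Reagents that add atoms: 2-(trimethylsilyl)ethanol, C[Si](C)(C)CCO
Why: Titanate-catalysed transesterification is neutral, leaves the β-hydroxy stereocentre untouched and installs an ester that fluoride can remove at the end.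

Step 2
Reactants: 2 2-(trimethylsilyl)ethyl (R)-3-hydroxybutanoate
Product: 3 2-(trimethylsilyl)ethyl (2R,3R)-3-hydroxy-2-methylbutanoate
Conditions: LiN(iPr)2 (2.2 equiv), THF, −78 → −20 °C; MeI, −78 → 0 °C; H2O
Reagents that add atoms: iodomethane, CI
Why: Fráter–Seebach alkylation, in which the lithium-chelated dianion is methylated anti to the carbinol methyl group, should give the anti (2R,3R) ester.

Step 3
Reactants: 4 (+)-dihydrocarvone
Product: 5 (5R)-5-(2-hydroxypropan-2-yl)-2-methylcyclohexan-1-one
Conditions: Co(acac)2 (20 mol %), PhSiH3, O2 (1 atm), THF, rt; aq. Na2S2O3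
Reagents that add atoms: dioxygen, O=O
Why: Mukaiyama hydration adds water to the 1,1-disubstituted alkene in the Markovnikov sense by hydrogen-atom transfer and spares the ketone, giving the tertiary carbinol that becomes the lactone CMe2–O carbon.

Step 4
Reactants: 5 (5R)-5-(2-hydroxypropan-2-yl)-2-methylcyclohexan-1-one
Product: 6 bis(triethylsilyl) compound (tertiary silyl ether and tetrasubstituted silyl enol ether)
Conditions: Et3SiCl (3 equiv), NaI, Et3N, MeCN, rt
Reagents that add atoms: chlorotriethylsilane, CC[Si](Cl)(CC)CC
Why: The iodosilane formed in the flask silylates the tertiary alcohol and, under equilibrating conditions, gives the thermodynamic methyl-bearing silyl enol ether, which also erases the epimeric methyl centre.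

Step 5
Reactants: 6 bis(triethylsilyl) compound
Product: 7 siloxycyclopropane (6-methyl-1-(triethylsilyloxy)bicyclo[4.1.0]heptane bearing the silyloxy-isopropyl group)
Conditions: Et2Zn, CH2I2, CH2Cl2, 0 °C
Reagents that add atoms: diiodomethane, ICI
Why: Simmons–Smith (Furukawa) cyclopropanation is fastest at the electron-rich silyl enol ether, and the diastereomer ratio is irrelevant because both cyclopropane stereocentres are lost in the next step.

Step 6
Reactants: 7 siloxycyclopropane
Product: 9 (6R)-3-methyl-6-[2-(triethylsilyloxy)propan-2-yl]cyclohept-2-en-1-one, via β-chloro ketone 8 (not isolated)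
Conditions: FeCl3 (2.2 equiv), DMF, 0 °C → rt; then NaOAc, MeOH, 65 °C
Reagents that add atoms: none
Why: One-electron oxidation of the siloxycyclopropane by FeCl3 cleaves the internal bond to the tertiary radical, which is chlorinated, and loss of HCl gives the ring-expanded 3-methylcycloheptenone (Saegusa-type one-carbon ring expansion).

Step 7
Reactants: 9 (6R)-3-methyl-6-[2-(triethylsilyloxy)propan-2-yl]cyclohept-2-en-1-one
Product: 11 Mannich base (β-quaternary ketone with CH2NMe2 on the α-carbon next to the new centre), via aluminium enolate 10 (not isolated)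
Conditions: HC≡CSiMe3, iBu2AlH, hexanes, 55 °C; then 9, Cu(OTf)2 (5 mol %), chiral sulfonate-bearing imidazolinium salt (N-heterocyclic carbene precursor, 5 mol %), THF, −15 °C; then CH2=NMe2+ I−, CH2Cl2, −15 °C → rt
Reagents that add atoms: diisobutyl[1-(trimethylsilyl)ethenyl]aluminium, C=C([Si](C)(C)C)[Al](CC(C)C)CC(C)C; N,N-dimethylmethyleneiminium iodide (Eschenmoser's salt), C=[N+](C)C.[I-]
Why: Copper-catalysed asymmetric conjugate addition of the α-silylvinylalane to the β-methyl enone should set the (S) quaternary carbon under ligand control, and the regiodefined aluminium enolate is aminomethylated (Mannich) at the hindered α-carbon that later kinetic enolisation could not reach.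

Step 8
Reactants: 11 Mannich base
Product: 13 (3S,6R)-3-methyl-2-methylidene-6-[2-(triethylsilyloxy)propan-2-yl]-3-[1-(trimethylsilyl)ethenyl]cycloheptan-1-one, via ammonium iodide 12 (not isolated)
Conditions: MeI, CH2Cl2, rt; then aq. NaHCO3, CH2Cl2, rt
Reagents that add atoms: none
Why: Quaternisation and E1cB loss of trimethylamine give the exocyclic enone, which cannot isomerise into the ring because the neighbouring carbon is quaternary.

Step 9
Reactants: 13 exocyclic enone; 3 2-(trimethylsilyl)ethyl (2R,3R)-3-hydroxy-2-methylbutanoate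
Product: 14 Michael adduct (δ-keto β-hydroxy ester with the acyclic quaternary carbon)
Conditions: 3 (1.3 equiv), LiN(iPr)2 (2.8 equiv), THF, −78 → −30 °C; 13, −78 → −30 °C; AcOH; then DBU (0.3 equiv), toluene, 40 °C
Reagents that add atoms: none
Why: In this Fráter–Seebach-type Michael addition the chelated dianion adds 1,4 to the unhindered exocyclic enone through the face anti to the carbinol methyl, which should fix the acyclic quaternary carbon as R, and the ring CH next to the ketone equilibrates to place the new chain trans to the bulky silylvinyl group.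

Step 10
Reactants: 14 Michael adduct
Product: 15 tert-butyldimethylsilyl ether of 14
Conditions: tBuMe2SiOTf, 2,6-lutidine, CH2Cl2, −78 → 0 °C
Reagents that add atoms: tert-butyldimethylsilyl triflate, CC(C)(C)[Si](C)(C)OS(=O)(=O)C(F)(F)F
Why: The silyl triflate protects the hindered secondary alcohol (the open hydroxy ketone is drawn out of its lactol equilibrium), so that later enolate and triflation steps see only the ring ketone.

Step 11
Reactants: 15 silyl ether
Product: 16 alkenyl iodide (C(I)=CH2 in place of C(SiMe3)=CH2)
Conditions: N-iodosuccinimide, 2,6-lutidine (0.5 equiv), (CF3)2CHOH, 0 °C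
Reagents that add atoms: N-iodosuccinimide, O=C1CCC(=O)N1I
Why: Ipso-iododesilylation through the β-silyl cation replaces silicon by iodine on the same alkene carbon, and it is run before any electron-rich diene is present.

Step 12
Reactants: 16 alkenyl iodide
Product: 17 acrylate (C(=CH2)CO2Me on the ring quaternary carbon)
Conditions: PdCl2(PPh3)2 (5 mol %), CO (1 atm), MeOH, Et3N, DMF, 60 °C
Reagents that add atoms: carbon monoxide, [C-]#[O+]; methanol, CO
Why: Palladium-catalysed methoxycarbonylation of the alkenyl iodide (oxidative addition, CO insertion, methanolysis) gives the α-substituted acrylate that serves as the two-carbon partner of the key step.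

Step 13
Reactants: 17 acrylate
Product: 19 cycloheptenone (C=C between the former α-CH2 and the carbon bearing the silyloxy-isopropyl group), via trimethylsilyl enol ether 18 (not isolated)
Conditions: LiN(iPr)2, Me3SiCl (premixed), THF, −78 °C; then Pd(OAc)2 (10 mol %), O2 (1 atm), DMSO, rt
Reagents that add atoms: none
Why: Kinetic deprotonation with in-flask silylation takes the α-CH2 and not the hindered methine, and Saegusa–Ito oxidation (β-hydride elimination from the palladium enolate, zerovalent palladium reoxidised by O2) gives the enone and erases the terpene-derived stereocentre.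

Step 14
Reactants: 19 cycloheptenone
Product: 20 β,γ-unsaturated ketone carrying CH2CO2Me on the α-carbon
Conditions: KN(SiMe3)2 (1.05 equiv), THF, −78 °C; BrCH2CO2Me (3 equiv), −78 → −40 °C
Reagents that add atoms: methyl bromoacetate, COC(=O)CBr
Why: γ-Deprotonation gives the extended dienolate, which is alkylated at its α-carbon as such enolates normally are, so the acetate arm is attached and the double bond moves to its position in the target diene.

Step 15
Reactants: 20 β,γ-unsaturated ketone
Product: 21 dienyl triflate
Conditions: KN(SiMe3)2 (1.1 equiv), THF, −78 °C; PhNTf2, −78 → 0 °C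
Reagents that add atoms: N-phenylbis(trifluoromethanesulfonimide), O=S(=O)(N(c1ccccc1)S(=O)(=O)C(F)(F)F)C(F)(F)F
Why: The remaining α-proton is doubly activated (ketone and allylic), so it alone is removed and O-triflation of the dienolate gives the 2-triflyloxy-1,3-diene regiospecifically without touching the ring CH stereocentre.

Step 16
Reactants: 21 dienyl triflate
Product: 22 methyl-substituted diene (ring-B diene complete)
Conditions: MeZnCl (2 M in THF, 2 equiv), Pd(PPh3)4 (5 mol %), THF, 50 °C
Reagents that add atoms: methylzinc chloride, C[Zn]Cl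
Why: Negishi coupling of the alkenyl triflate installs the vinylic methyl group, and the esters and the hindered acrylate are inert to the organozinc.

Step 17
Reactants: 22 methyl-substituted diene
Product: 23 lactone hydroxy acid (rings A and B complete)
Conditions: Bu4NF (6 equiv), THF, 0 °C → rt; 1 M HCl work-up
Reagents that add atoms: none
Why: Fluoride removes all three silicon groups: the freed tertiary alkoxide closes the six-membered lactone on the methyl ester, and the silylethyl ester fragments to the carboxylate before the hindered secondary silyl ether is cleaved, which disfavours retro-aldol.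

Step 18
Reactants: 23 lactone hydroxy acid
Product: 24 lactone β-keto acid (acetyl group unveiled)
Conditions: Dess–Martin periodinane (1.5 equiv), CH2Cl2, 0 °C; used crude and cold
Reagents that add atoms: none
Why: Dess–Martin oxidation converts the secondary alcohol into the acetyl ketone under neutral conditions that spare the diene, the lactone and the free acid.

Step 19
Reactants: 24 lactone β-keto acid
Product: 26 α-diazo ketone (2-diazopropanoyl and acetyl groups on the acyclic quaternary carbon), via acid chloride 25 (not isolated)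
Conditions: (COCl)2, DMF (cat.), CH2Cl2, −10 °C; then CH3CHN2 (from N-ethyl-N-nitrosourea, KOH), Et3N, Et2O, −40 → 0 °C
Reagents that add atoms: diazoethane, CC=[N+]=[N-]
Why: Acylation of diazoethane by the acid chloride (Arndt–Eistert-type diazo ketone synthesis with amine as HCl scavenger; no ketene can form at the quaternary carbon) gives the α-methyl diazo ketone, and low temperature favours acylation over dipolar addition to the hindered acrylate.

Step 20
Reactants: 26 α-diazo ketone
Product: 28 oxygen-bridged cycloadduct (rings C and D closed, one oxygen spanning ring D), via carbonyl ylide 27 (not isolated)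
Conditions: Rh2(O2CtBu)4 (2 mol %), CH2Cl2 (0.002 M, slow addition), 0 °C → rt
Reagents that add atoms: none
Why: Loss of N2 at dirhodium tetrapivalate gives a rhodium carbenoid at the methyl-bearing carbon, which is attacked by the oxygen of the 1,3-disposed acetyl group to close a five-membered cyclic carbonyl ylide (enolisation is blocked by the quaternary carbon between the carbonyls), and this dipole adds across the tethered acrylate in a concerted suprafacial [3+2] cycloaddition; the closest known reaction type is the tandem carbonyl-ylide formation/intramolecular dipolar cycloaddition of α-diazo ketones. Ring C closes as a six-membered chair through the three-atom tether, which is only possible when the ester-bearing alkene carbon bonds to the acetyl-derived ylide terminus, and ring D closes in the same event as a boat held by the oxygen bridge (a 7-oxabicyclo[2.2.1]heptanone), so the regiochemistry is tether-enforced, with the tether endo and the ester exo to the oxygen bridge. The three new stereocentres (ester-bearing quaternary carbon, methyl carbinol carbon, oxygenated bridge carbon) follow from addition to the ylide face that carries the tether, that is, from the pre-set acyclic quaternary carbon and the trans-disposed ring-B substituents. The ring oxygen necessarily ends up syn on both termini, which is the cis relation of the tertiary OH and the epoxide oxygen in the target. The step needs ylide formation to outrun 1,2-hydride shift of the α-methyl carbenoid and cyclopropanation of the diene; the fast five-ring closure onto the neighbouring ketone, the bulky pivalate ligands, low temperature and high dilution should secure this, and the electron-poor acrylate is the matched partner for the electron-rich ylide.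

Step 21
Reactants: 28 oxygen-bridged cycloadduct
Product: 30 exo-methylene hydroxy ketone (target lacking the epoxide oxygen), via trimethylsilyl ether 29 (not isolated)
Conditions: Me3SiOTf, 2,6-lutidine, CH2Cl2, −78 → 0 °C; then 1 M HCl, THF, 0 °C
Reagents that add atoms: none
Why: Silylation of the strained bridging oxygen triggers ionisation at the tertiary bridge carbon (the other terminus is α to the ketone and cannot ionise) and, since both neighbours are quaternary, the only β-hydrogens are on the methyl group, so E1-type eliminative ether opening should give the exocyclic methylene and the silylated tertiary alcohol, which is freed on work-up with its configuration intact.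

Step 22
Reactants: 30 exo-methylene hydroxy ketone
Product: 31 CNP0605450.1
Conditions: VO(acac)2 (5 mol %), tBuOOH (in decane, 1.5 equiv), CH2Cl2, 0 °C → rt
Reagents that add atoms: tert-butyl hydroperoxide, CC(C)(C)OO
Why: In this vanadium-catalysed hydroxyl-directed epoxidation the hydroperoxide bound at the vanadate ester of the tertiary alcohol reaches only the nearby exocyclic alkene (the remote electron-rich diene is not epoxidised by this system) and delivers oxygen to the alkene face on the carbinol side, which is also the face not shielded by the axial methyl group of ring C.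

**Compound list**

1 | methyl (R)-3-hydroxybutanoate | C[C@@H](O)CC(=O)OC | starting material
2 | 2-(trimethylsilyl)ethyl (R)-3-hydroxybutanoate | C[C@@H](O)CC(=O)OCC[Si](C)(C)C | intermediate
3 | 2-(trimethylsilyl)ethyl (2R,3R)-3-hydroxy-2-methylbutanoate | C[C@@H](O)[C@@H](C)C(=O)OCC[Si](C)(C)C | intermediate
4 | (+)-dihydrocarvone, (5R)-2-methyl-5-(prop-1-en-2-yl)cyclohexan-1-one (C2 epimers) | CC1CC[C@H](CC1=O)C(C)=C | starting material
5 | (5R)-5-(2-hydroxypropan-2-yl)-2-methylcyclohexan-1-one (C2 epimers) | CC1CC[C@H](CC1=O)C(C)(C)O | intermediate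
6 | triethyl({(5R)-2-methyl-5-[2-(triethylsilyloxy)propan-2-yl]cyclohex-1-en-1-yl}oxy)silane | CC1=C(O[Si](CC)(CC)CC)C[C@@H](CC1)C(C)(C)O[Si](CC)(CC)CC | intermediate
7 | 6-methyl-1-(triethylsilyloxy)-3-[2-(triethylsilyloxy)propan-2-yl]bicyclo[4.1.0]heptane (3R; cyclopropane diastereomers) | CC12CC[C@H](CC1(C2)O[Si](CC)(CC)CC)C(C)(C)O[Si](CC)(CC)CC | intermediate
8 | (6R)-3-chloro-3-methyl-6-[2-(triethylsilyloxy)propan-2-yl]cycloheptan-1-one (C3 epimers) | O=C1CC(C)(Cl)CC[C@H](C1)C(C)(C)O[Si](CC)(CC)CC | intermediate
9 | (6R)-3-methyl-6-[2-(triethylsilyloxy)propan-2-yl]cyclohept-2-en-1-one | O=C1C=C(C)CC[C@H](C1)C(C)(C)O[Si](CC)(CC)CC | intermediate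
10 | diisobutylaluminium enolate of (3S,6R)-3-methyl-6-[2-(triethylsilyloxy)propan-2-yl]-3-[1-(trimethylsilyl)ethenyl]cycloheptanone (enolate towards C2) | C=C([Si](C)(C)C)[C@@]1(C)CC[C@@H](C(C)(C)O[Si](CC)(CC)CC)CC(O[Al](CC(C)C)CC(C)C)=C1 | intermediate
11 | (3S,6R)-2-[(dimethylamino)methyl]-3-methyl-6-[2-(triethylsilyloxy)propan-2-yl]-3-[1-(trimethylsilyl)ethenyl]cycloheptan-1-one (C2 epimers) | C=C([Si](C)(C)C)[C@@]1(C)CC[C@@H](C(C)(C)O[Si](CC)(CC)CC)CC(=O)C1CN(C)C | intermediate
12 | trimethylammonium iodide derived from 11 | C=C([Si](C)(C)C)[C@@]1(C)CC[C@@H](C(C)(C)O[Si](CC)(CC)CC)CC(=O)C1C[N+](C)(C)C.[I-] | intermediate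
13 | (3S,6R)-3-methyl-2-methylidene-6-[2-(triethylsilyloxy)propan-2-yl]-3-[1-(trimethylsilyl)ethenyl]cycloheptan-1-one | C=C([Si](C)(C)C)[C@@]1(C)CC[C@@H](C(C)(C)O[Si](CC)(CC)CC)CC(=O)C1=C | intermediate
14 | 2-(trimethylsilyl)ethyl (2R,3R)-3-hydroxy-2-methyl-2-{[(1R,2S,5R)-2-methyl-7-oxo-5-[2-(triethylsilyloxy)propan-2-yl]-2-[1-(trimethylsilyl)ethenyl]cycloheptyl]methyl}butanoate (side chain trans to the silylvinyl group) | C=C([Si](C)(C)C)[C@@]1(C)CC[C@@H](C(C)(C)O[Si](CC)(CC)CC)CC(=O)[C@@H]1C[C@](C)([C@@H](C)O)C(=O)OCC[Si](C)(C)C | intermediate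
15 | 3-O-tert-butyldimethylsilyl ether of 14 | C=C([Si](C)(C)C)[C@@]1(C)CC[C@@H](C(C)(C)O[Si](CC)(CC)CC)CC(=O)[C@@H]1C[C@](C)([C@@H](C)O[Si](C)(C)C(C)(C)C)C(=O)OCC[Si](C)(C)C | intermediate
16 | 1-iodoethenyl analogue of 15 (iodine in place of the trimethylsilyl group) | C=C(I)[C@@]1(C)CC[C@@H](C(C)(C)O[Si](CC)(CC)CC)CC(=O)[C@@H]1C[C@](C)([C@@H](C)O[Si](C)(C)C(C)(C)C)C(=O)OCC[Si](C)(C)C | intermediate
17 | acrylate: as 16 with C(=CH2)CO2Me on the ring quaternary carbon | COC(=O)C(=C)[C@@]1(C)CC[C@@H](C(C)(C)O[Si](CC)(CC)CC)CC(=O)[C@@H]1C[C@](C)([C@@H](C)O[Si](C)(C)C(C)(C)C)C(=O)OCC[Si](C)(C)C | intermediate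
18 | trimethylsilyl enol ether of 17 (towards the ring CH2) | COC(=O)C(=C)[C@@]1(C)CC[C@@H](C(C)(C)O[Si](CC)(CC)CC)C=C(O[Si](C)(C)C)[C@@H]1C[C@](C)([C@@H](C)O[Si](C)(C)C(C)(C)C)C(=O)OCC[Si](C)(C)C | intermediate
19 | cyclohept-2-enone derived from 17 (β-carbon bears the silyloxy-isopropyl group) | COC(=O)C(=C)[C@@]1(C)CCC(C(C)(C)O[Si](CC)(CC)CC)=CC(=O)[C@@H]1C[C@](C)([C@@H](C)O[Si](C)(C)C(C)(C)C)C(=O)OCC[Si](C)(C)C | intermediate
20 | β,γ-unsaturated ketone with CH2CO2Me on the α-carbon (epimers at that carbon) | COC(=O)C(=C)[C@@]1(C)CC=C(C(C)(C)O[Si](CC)(CC)CC)C(CC(=O)OC)C(=O)[C@@H]1C[C@](C)([C@@H](C)O[Si](C)(C)C(C)(C)C)C(=O)OCC[Si](C)(C)C | intermediate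
21 | dienyl triflate (2-triflyloxy-1,3-diene in ring B) | COC(=O)C(=C)[C@@]1(C)CC=C(C(C)(C)O[Si](CC)(CC)CC)C(CC(=O)OC)=C(OS(=O)(=O)C(F)(F)F)[C@@H]1C[C@](C)([C@@H](C)O[Si](C)(C)C(C)(C)C)C(=O)OCC[Si](C)(C)C | intermediate
22 | methyl-substituted ring-B diene (methyl in place of the triflate) | COC(=O)C(=C)[C@@]1(C)CC=C(C(C)(C)O[Si](CC)(CC)CC)C(CC(=O)OC)=C(C)[C@@H]1C[C@](C)([C@@H](C)O[Si](C)(C)C(C)(C)C)C(=O)OCC[Si](C)(C)C | intermediate
23 | ring-A/B lactone-diene with acrylate and (2R,3R)-2-carboxy-3-hydroxy-2-methylbutyl side chain | COC(=O)C(=C)[C@@]1(C)CC=C2C(CC(=O)OC2(C)C)=C(C)[C@@H]1C[C@](C)([C@@H](C)O)C(=O)O | intermediate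
24 | β-keto acid: as 23 with the carbinol oxidised to acetyl | COC(=O)C(=C)[C@@]1(C)CC=C2C(CC(=O)OC2(C)C)=C(C)[C@@H]1C[C@](C)(C(C)=O)C(=O)O | intermediate
25 | acid chloride of 24 | COC(=O)C(=C)[C@@]1(C)CC=C2C(CC(=O)OC2(C)C)=C(C)[C@@H]1C[C@](C)(C(C)=O)C(Cl)=O | intermediate
26 | α-diazo ketone: acyclic (R) quaternary carbon bearing acetyl and 2-diazopropanoyl groups | COC(=O)C(=C)[C@@]1(C)CC=C2C(CC(=O)OC2(C)C)=C(C)[C@@H]1C[C@](C)(C(C)=O)C(=O)C(C)=[N+]=[N-] | intermediate
27 | five-membered cyclic carbonyl ylide derived from 26 | COC(=O)C(=C)[C@@]1(C)CC=C2C(CC(=O)OC2(C)C)=C(C)[C@@H]1C[C@]3(C)C(C)=[O+][C-](C)C3=O | intermediate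
28 | oxygen-bridged cycloadduct: target skeleton with one oxygen joining the carbinol carbon and the methyl-bearing bridge carbon | COC(=O)[C@@]12C[C@@]4(C)O[C@]1(C)[C@@](C)(C[C@H]3C(C)=C5CC(=O)OC(C)(C)C5=CC[C@@]32C)C4=O | intermediate
29 | trimethylsilyl ether of 30 | COC(=O)[C@]12C[C@@](C)(O[Si](C)(C)C)C(=O)[C@](C)(C[C@H]3C(C)=C4CC(=O)OC(C)(C)C4=CC[C@@]31C)C2=C | intermediate
30 | exo-methylene hydroxy ketone (target with C=CH2 in place of the spiro-epoxide) | COC(=O)[C@]12C[C@@](C)(O)C(=O)[C@](C)(C[C@H]3C(C)=C4CC(=O)OC(C)(C)C4=CC[C@@]31C)C2=C | intermediate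
31 | CNP0605450.1 | COC(=O)[C@]12C[C@@](C)(O)C(=O)[C@](C)(C[C@H]3C(C)=C4CC(=O)OC(C)(C)C4=CC[C@@]31C)[C@]21CO1 | target

**Totals and risks**

Total step count: 22. Longest linear sequence: 20 steps (steps 3–22, from (+)-dihydrocarvone).

Steps most likely to fail:

Step 21. The silyl triflate may ionise the tertiary allylic C–O bond of the lactone as well as the bridging ether, and the bridge cation may undergo a 1,2-acyl or alkyl shift before it loses a methyl proton. The fallback sets out from 28 and comes back at 30. The α-alkoxy ketone C–O bond is cleaved reductively with SmI2 (THF/MeOH, −78 °C) to the tertiary bridge alcohol with an α-CH(Me) ketone, hydroxy ketone F1. Burgess dehydration, for which only the methyl hydrogens are available, gives the exo-methylene ketone F2. The ketone enolate (KN(SiMe3)2, 2.2 equiv so that the lactone α-position is also covered, −78 °C) is then hydroxylated with 2-(phenylsulfonyl)-3-phenyloxaziridine from the open exo face to return to 30.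

Step 9. The strongly basic dianion may enolise the enone or add 1,2, the hindered β-alkoxide may undergo retro-aldol, and equilibration of the ring CH may stay incomplete. The fallback sets out from 3 and 13 and comes back at 15, leaving out step 10. Compound 3 is silylated (tBuMe2SiCl, imidazole) to the silyl ether F3 and converted with LiN(iPr)2/Me3SiCl into the silyl ketene acetal F4. F4 is added to 13 in a Mukaiyama–Michael reaction (tBuMe2SiOTf cat., CH2Cl2, −78 °C), followed by mild acidic work-up of the silyl enol ether and the same DBU equilibration. Control of the acyclic quaternary carbon then rests on acyclic 1,2-induction and may be lower.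

Step 19. The β-keto acid may decarboxylate before activation, and excess diazoethane may add as a dipole to the acrylate. The fallback sets out from 23 and comes back at 26. Compound 23 is bis-silylated (Et3SiCl, imidazole) to the silyl ether silyl ester F5, which oxalyl chloride/DMF converts directly into the acid chloride F6 under neutral conditions. Acylation of 1.1 equiv of diazoethane with Et3N at −78 °C gives the silyloxy diazo ketone F7. Buffered desilylation (Bu4NF/AcOH) gives the hydroxy diazo ketone F8, and Dess–Martin oxidation then gives 26, so no β-keto acid is ever formed.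

Further compounds
F1 | step 21 | hydroxy ketone: tertiary bridge alcohol with methyl, α-CH(Me) ketone (epimers at that carbon) | COC(=O)[C@]12CC(C)C(=O)[C@](C)(C[C@H]3C(C)=C4CC(=O)OC(C)(C)C4=CC[C@@]31C)[C@@]2(C)O
F2 | step 21 | exo-methylene ketone with α-CH(Me) | COC(=O)[C@]12CC(C)C(=O)[C@](C)(C[C@H]3C(C)=C4CC(=O)OC(C)(C)C4=CC[C@@]31C)C2=C
F3 | step 9 | 2-(trimethylsilyl)ethyl (2R,3R)-3-(tert-butyldimethylsilyloxy)-2-methylbutanoate | C[C@@H](O[Si](C)(C)C(C)(C)C)[C@@H](C)C(=O)OCC[Si](C)(C)C
F4 | step 9 | trimethylsilyl ketene acetal of F3 | C[C@@H](O[Si](C)(C)C(C)(C)C)C(C)=C(OCC[Si](C)(C)C)O[Si](C)(C)C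
F5 | step 19 | triethylsilyl ether triethylsilyl ester of 23 | COC(=O)C(=C)[C@@]1(C)CC=C2C(CC(=O)OC2(C)C)=C(C)[C@@H]1C[C@](C)([C@@H](C)O[Si](CC)(CC)CC)C(=O)O[Si](CC)(CC)CC
F6 | step 19 | silyloxy acid chloride | COC(=O)C(=C)[C@@]1(C)CC=C2C(CC(=O)OC2(C)C)=C(C)[C@@H]1C[C@](C)([C@@H](C)O[Si](CC)(CC)CC)C(Cl)=O
F7 | step 19 | silyloxy α-diazo ketone | COC(=O)C(=C)[C@@]1(C)CC=C2C(CC(=O)OC2(C)C)=C(C)[C@@H]1C[C@](C)([C@@H](C)O[Si](CC)(CC)CC)C(=O)C(C)=[N+]=[N-]
F8 | step 19 | hydroxy α-diazo ketone | COC(=O)C(=C)[C@@]1(C)CC=C2C(CC(=O)OC2(C)C)=C(C)[C@@H]1C[C@](C)([C@@H](C)O)C(=O)C(C)=[N+]=[N-]
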